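**Retrosynthetic overview**
1. Target ⇒ C8 allyl carbinol (allyl → prenyl by cross-metathesis with 2-methylbut-2-ene) ⇒ C8 enal (catalytic asymmetric allylboration sets 8R).
2. C8 enal ⇒ 5-acetoxy geranyl-type umbelliferone ether, by E-selective Riley oxidation of the terminal E-methyl (fixes 6E).
3. That ether ⇒ (2E,5S)-3,7-dimethylocta-2,6-diene-1,5-diol + umbelliferone (Mitsunobu at C1, then acetylation at C5).
4. Diol ⇒ (S)-6-methylhept-5-en-1-yn-4-ol (carboalumination/hydroxymethylation sets 2E) ⇒ 3-methylbut-2-enal + allenylboronate (catalytic asymmetric propargylboration sets 5S).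
5. No ring is formed; the coumarin bicycle is bought intact as umbelliferone, and no protecting group is used.

Assumption: chain carbons are numbered C1 (OCH2) to C12 as in the farnesyl chain and chain names use this numbering; all starting materials and both enantiomers of TRIP phosphoric acid (the BINOL hydrogen phosphate with 2,4,6-triisopropylphenyl groups at C3 and C3′) are bought.

**Step 1**
Reactants: 1 3-methylbut-2-enal; 2 allenylboronic acid pinacol ester
Product: 4 (S)-6-methylhept-5-en-1-yn-4-ol, via pinacolborate ester 3 (not isolated)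
Conditions: (S)-TRIP phosphoric acid (10 mol %), 4 Å molecular sieves, toluene, −20 °C; aq. NaHCO3
Reagents that add atoms: allenylboronic acid pinacol ester, C=C=CB1OC(C)(C)C(C)(C)O1
Why: Chiral-phosphoric-acid-catalysed propargylboration (SE2′, six-membered transition state) gives 1,2-addition only, and the (S)-acid sends the boronate to the Si face of the enal, setting C5 as S.

**Step 2**
Reactants: 4 (S)-6-methylhept-5-en-1-yn-4-ol; 5 trimethylaluminium; 6 paraformaldehyde
Product: 9 (2E,5S)-3,7-dimethylocta-2,6-diene-1,5-diol, via alkenyldimethylalane 7 (not isolated), via lithium alkenylalanate 8 (not isolated)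
Conditions: AlMe3 (3 equiv), Cp2ZrCl2 (0.25 equiv), CH2Cl2, 0 °C to rt; n-BuLi, THF, −30 °C; (CH2O)n, rt; aq. potassium sodium tartrate
Reagents that add atoms: trimethylaluminium, C[Al](C)C; paraformaldehyde (reacts as formaldehyde), C=O
Why: Negishi zirconium-catalysed carboalumination adds Me and Al syn across the terminal alkyne with Al on the terminal carbon, and hydroxymethylation of the alanate with retention fixes the 2E alkene while the hydroxyl rides along as its aluminium alkoxide.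

**Step 3**
Reactants: 9 (2E,5S)-3,7-dimethylocta-2,6-diene-1,5-diol; 10 umbelliferone (7-hydroxycoumarin)
Product: 11 7-{[(2E,5S)-5-hydroxy-3,7-dimethylocta-2,6-dien-1-yl]oxy}-2H-chromen-2-one
Conditions: PPh3 (1.1 equiv), DIAD (1.1 equiv), THF, 0 °C
Reagents that add atoms: umbelliferone, Oc1ccc2ccc(=O)oc2c1
Why: Mitsunobu etherification activates the unhindered primary allylic alcohol much faster than the secondary one, and the acidic phenol displaces the oxyphosphonium by SN2 without touching C5.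

**Step 4**
Reactants: 11 7-{[(2E,5S)-5-hydroxy-3,7-dimethylocta-2,6-dien-1-yl]oxy}-2H-chromen-2-one; 12 acetic anhydride
Product: 13 (2E,5S)-3,7-dimethyl-1-[(2-oxo-2H-chromen-7-yl)oxy]octa-2,6-dien-5-yl acetate
Conditions: Ac2O, pyridine, DMAP (cat.), CH2Cl2, 0 °C to rt
Reagents that add atoms: acetic anhydride, CC(=O)OC(C)=O
Why: DMAP-catalysed acylation of the only free hydroxyl proceeds with retention at C5.

**Step 5**
Reactants: 13 (2E,5S)-3,7-dimethyl-1-[(2-oxo-2H-chromen-7-yl)oxy]octa-2,6-dien-5-yl acetate; 14 tert-butyl hydroperoxide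
Product: 16 (2E,5S,6E)-3,7-dimethyl-8-oxo-1-[(2-oxo-2H-chromen-7-yl)oxy]octa-2,6-dien-5-yl acetate, via allylic alcohol 15 (not isolated)
Conditions: SeO2 (0.5 equiv), t-BuOOH (3 equiv), CH2Cl2, rt; then MnO2 (excess), CH2Cl2, rt
Reagents that add atoms: tert-butyl hydroperoxide, CC(C)(C)OO
Why: Riley allylic oxidation (ene reaction then [2,3]-sigmatropic shift) is E-selective and should favour the terminal isopropylidene methyl, because the internal 2,3-alkene is deactivated by the allylic aryloxy group and its only E-allylic CH2 sits next to the acetoxy carbon; MnO2 then converges the allylic alcohol to the 6E enal.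

**Step 6**
Reactants: 16 (2E,5S,6E)-3,7-dimethyl-8-oxo-1-[(2-oxo-2H-chromen-7-yl)oxy]octa-2,6-dien-5-yl acetate; 17 allylboronic acid pinacol ester
Product: 19 (2E,5S,6E,8R)-8-hydroxy-3,7-dimethyl-1-[(2-oxo-2H-chromen-7-yl)oxy]undeca-2,6,10-trien-5-yl acetate, via pinacolborate ester 18 (not isolated)
Conditions: (R)-TRIP phosphoric acid (5 mol %), toluene, −30 °C; aq. NaHCO3
Reagents that add atoms: allylboronic acid pinacol ester, C=CCB1OC(C)(C)C(C)(C)O1
Why: Chiral-phosphoric-acid-catalysed allylboration through a chair transition state tolerates the acetate and lactone, and the (R)-acid sends allyl to the Re face of the enal under catalyst control, setting C8 as R.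

**Step 7**
Reactants: 19 (2E,5S,6E,8R)-8-hydroxy-3,7-dimethyl-1-[(2-oxo-2H-chromen-7-yl)oxy]undeca-2,6,10-trien-5-yl acetate; 20 2-methylbut-2-ene
Product: 21 (2E,5S,6E,8R)-8-hydroxy-3,7,11-trimethyl-1-[(2-oxo-2H-chromen-7-yl)oxy]dodeca-2,6,10-trien-5-yl acetate (target)
Conditions: second-generation Grubbs catalyst RuCl2(=CHPh)(PCy3)(H2IMes) (5 mol %), 2-methylbut-2-ene (large excess), CH2Cl2, 35 °C
Reagents that add atoms: 2-methylbut-2-ene, CC=C(C)C
Why: Olefin cross-metathesis turns the terminal allyl group into prenyl, while the trisubstituted alkenes, the coumarin alkene and both stereocentres are left alone.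

**Compound list**
1 | 3-methylbut-2-enal | CC(C)=CC=O | starting material
2 | allenylboronic acid pinacol ester | C=C=CB1OC(C)(C)C(C)(C)O1 | starting material
3 | 2-{[(4S)-6-methylhept-5-en-1-yn-4-yl]oxy}-4,4,5,5-tetramethyl-1,3,2-dioxaborolane | C#CC[C@H](OB1OC(C)(C)C(C)(C)O1)C=C(C)C | intermediate (not isolated)
4 | (S)-6-methylhept-5-en-1-yn-4-ol | C#CC[C@H](O)C=C(C)C | intermediate
5 | trimethylaluminium | C[Al](C)C | starting material
6 | paraformaldehyde (as formaldehyde) | C=O | starting material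
7 | dimethyl[(1E,4S)-4-(dimethylalumanyloxy)-2,6-dimethylhepta-1,5-dien-1-yl]alumane | C[Al](C)/C=C(\C)C[C@H](O[Al](C)C)C=C(C)C | intermediate (not isolated)
8 | lithium butyl[(1E,4S)-4-(dimethylalumanyloxy)-2,6-dimethylhepta-1,5-dien-1-yl]dimethylaluminate | [Li+].CCCC[Al-](C)(C)/C=C(\C)C[C@H](O[Al](C)C)C=C(C)C | intermediate (not isolated)
9 | (2E,5S)-3,7-dimethylocta-2,6-diene-1,5-diol | OC/C=C(C)/C[C@H](O)C=C(C)C | intermediate
10 | umbelliferone (7-hydroxy-2H-chromen-2-one) | Oc1ccc2ccc(=O)oc2c1 | starting material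
11 | 7-{[(2E,5S)-5-hydroxy-3,7-dimethylocta-2,6-dien-1-yl]oxy}-2H-chromen-2-one | O[C@H](C=C(C)C)C/C(C)=C/COc1ccc2ccc(=O)oc2c1 | intermediate
12 | acetic anhydride | CC(=O)OC(C)=O | starting material
13 | (2E,5S)-3,7-dimethyl-1-[(2-oxo-2H-chromen-7-yl)oxy]octa-2,6-dien-5-yl acetate | CC(=O)O[C@H](C=C(C)C)C/C(C)=C/COc1ccc2ccc(=O)oc2c1 | intermediate
14 | tert-butyl hydroperoxide | CC(C)(C)OO | starting material
15 | (2E,5S,6E)-8-hydroxy-3,7-dimethyl-1-[(2-oxo-2H-chromen-7-yl)oxy]octa-2,6-dien-5-yl acetate | CC(=O)O[C@H](/C=C(\C)CO)C/C(C)=C/COc1ccc2ccc(=O)oc2c1 | intermediate (not isolated)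
16 | (2E,5S,6E)-3,7-dimethyl-8-oxo-1-[(2-oxo-2H-chromen-7-yl)oxy]octa-2,6-dien-5-yl acetate | CC(=O)O[C@H](/C=C(\C)C=O)C/C(C)=C/COc1ccc2ccc(=O)oc2c1 | intermediate
17 | allylboronic acid pinacol ester | C=CCB1OC(C)(C)C(C)(C)O1 | starting material
18 | (2E,5S,6E,8R)-3,7-dimethyl-1-[(2-oxo-2H-chromen-7-yl)oxy]-8-[(4,4,5,5-tetramethyl-1,3,2-dioxaborolan-2-yl)oxy]undeca-2,6,10-trien-5-yl acetate | CC(=O)O[C@H](/C=C(\C)[C@H](OB1OC(C)(C)C(C)(C)O1)CC=C)C/C(C)=C/COc1ccc2ccc(=O)oc2c1 | intermediate (not isolated)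
19 | (2E,5S,6E,8R)-8-hydroxy-3,7-dimethyl-1-[(2-oxo-2H-chromen-7-yl)oxy]undeca-2,6,10-trien-5-yl acetate | CC(=O)O[C@H](/C=C(\C)[C@H](O)CC=C)C/C(C)=C/COc1ccc2ccc(=O)oc2c1 | intermediate
20 | 2-methylbut-2-ene | CC=C(C)C | starting material
21 | (2E,5S,6E,8R)-8-hydroxy-3,7,11-trimethyl-1-[(2-oxo-2H-chromen-7-yl)oxy]dodeca-2,6,10-trien-5-yl acetate | CC(=O)O[C@H](/C=C(\C)[C@H](O)CC=C(C)C)C/C(C)=C/COc1ccc2ccc(=O)oc2c1 | target

**Step count and risk**
Total steps: 7 (step 5 is one telescoped two-stage oxidation). Longest linear sequence: 7 steps from 3-methylbut-2-enal.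

The three steps most likely to fail:

- **Step 5** (site-selectivity of the Riley oxidation between two allylically oxygenated trisubstituted alkenes; modest conversion). The fallback sets out from 4 and comes back at 15. The E-methyl is oxidised while the isopropylidene is still the only alkene (SeO2, t-BuOOH, CH2Cl2; NaBH4 to return any enal), giving (2E,4S)-2-methylhept-2-en-6-yne-1,4-diol F1. The primary hydroxyl is silylated (TBDPSCl, imidazole) to (2E,4S)-1-[(tert-butyldiphenylsilyl)oxy]-2-methylhept-2-en-6-yn-4-ol F2. Carboalumination and hydroxymethylation as in step 2 give (2E,5S,6E)-8-[(tert-butyldiphenylsilyl)oxy]-3,7-dimethylocta-2,6-diene-1,5-diol F3. Mitsunobu coupling with 10 gives 7-{[(2E,5S,6E)-8-[(tert-butyldiphenylsilyl)oxy]-5-hydroxy-3,7-dimethylocta-2,6-dien-1-yl]oxy}-2H-chromen-2-one F4. Acetylation gives (2E,5S,6E)-8-[(tert-butyldiphenylsilyl)oxy]-3,7-dimethyl-1-[(2-oxo-2H-chromen-7-yl)oxy]octa-2,6-dien-5-yl acetate F5. HF·pyridine then frees 15, which MnO2 takes to 16.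

- **Step 2** (Lewis-acidic carboalumination of an ionisable allylic alkoxide and trapping of the alanate). The fallback sets out from 4 and comes back at 9. The dianion of 4 (n-BuLi, 2.2 equiv) is hydroxymethylated with (CH2O)n to (5S)-7-methyloct-6-en-2-yne-1,5-diol F6. NaAlH2(OCH2CH2OCH3)2 adds hydride trans under direction of the propargylic alkoxide, and I2 traps the alkenylaluminate as (2Z,5S)-3-iodo-7-methylocta-2,6-diene-1,5-diol F7. Me2CuLi replaces iodine by methyl with retention to give 9.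

- **Step 3** (chemoselectivity of the Mitsunobu reaction between the primary and the activated secondary allylic alcohol). The fallback sets out from 9 and comes back at 11. MsCl, LiCl and 2,4,6-collidine in DMF at 0 °C convert only the primary allylic alcohol into (2E,5S)-1-chloro-3,7-dimethylocta-2,6-dien-5-ol F8, which alkylates 10 (K2CO3, acetone) to give 11.

**Further compounds**
F1 | step 5 | (2E,4S)-2-methylhept-2-en-6-yne-1,4-diol | C#CC[C@H](O)/C=C(\C)CO
F2 | step 5 | (2E,4S)-1-[(tert-butyldiphenylsilyl)oxy]-2-methylhept-2-en-6-yn-4-ol | C#CC[C@H](O)/C=C(\C)CO[Si](c1ccccc1)(c1ccccc1)C(C)(C)C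
F3 | step 5 | (2E,5S,6E)-8-[(tert-butyldiphenylsilyl)oxy]-3,7-dimethylocta-2,6-diene-1,5-diol | OC/C=C(C)/C[C@H](O)/C=C(\C)CO[Si](c1ccccc1)(c1ccccc1)C(C)(C)C
F4 | step 5 | 7-{[(2E,5S,6E)-8-[(tert-butyldiphenylsilyl)oxy]-5-hydroxy-3,7-dimethylocta-2,6-dien-1-yl]oxy}-2H-chromen-2-one | O[C@H](/C=C(\C)CO[Si](c1ccccc1)(c1ccccc1)C(C)(C)C)C/C(C)=C/COc1ccc2ccc(=O)oc2c1
F5 | step 5 | (2E,5S,6E)-8-[(tert-butyldiphenylsilyl)oxy]-3,7-dimethyl-1-[(2-oxo-2H-chromen-7-yl)oxy]octa-2,6-dien-5-yl acetate | CC(=O)O[C@H](/C=C(\C)CO[Si](c1ccccc1)(c1ccccc1)C(C)(C)C)C/C(C)=C/COc1ccc2ccc(=O)oc2c1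
F6 | step 2 | (5S)-7-methyloct-6-en-2-yne-1,5-diol | OCC#CC[C@H](O)C=C(C)C
F7 | step 2 | (2Z,5S)-3-iodo-7-methylocta-2,6-diene-1,5-diol | OC/C=C(I)/C[C@H](O)C=C(C)C
F8 | step 3 | (2E,5S)-1-chloro-3,7-dimethylocta-2,6-dien-5-ol | ClC/C=C(C)/C[C@H](O)C=C(C)C
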